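Target is one entry in a ledger that I keep on the starting material, the limiting reagent of a flask charged with 2.00 equiv of partner: each mole charged stands as target, as starting material, or as something the analysis does not show.

the same everywhere: free catalyst 0.6 mol%; second catalyst 0.05 mol%

|  | starting material | partner | remark | time |
|---|---|---|---|---|
| epsilon | 0.010 M | 1 equiv | run made earlier |  |
| eta | 0.010 M | 1.5 equiv | run made earlier |  |
| theta | 0.0050 M | 2 equiv | run made earlier |  |
| flask | 0.010 M | 2.00 equiv |  | 12 min |

- epsilon (time / min: target / %, starting material / %): 3.00: 24.1, 27.2; 4.00: 31.1, 25.0; 6.00: 41.2, 20.9; 8.00: 50.8, 17.9; 12.0: 62.4, 13.8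
- eta (time / min: target / %, starting material / %): 3.00: 34.2, 23.6; 4.00: 43.5, 20.9; 6.00: 58.1, 15.3; 8.00: 68.0, 11.5; 12.0: 81.4, 6.5
- theta (time / min: target / %, starting material / %): 3.00: 21.0, 28.6; 4.00: 27.8, 26.2; 6.00: 38.9, 22.1; 8.00: 48.3, 19.2; 12.0: 63.6, 13.6

(scatter of a reading: 0.3 percentage points)

- the analysis behind the earlier runs scatters by 0.3 percentage points, standard deviation

- the best time, 12 min at the latest, for target
- the amount of target, in percent of the starting material charged, at that time
- the first time at which target reaches 64%, in the same percent, in min

In the epsilon run at 6.00 min the books read 41.2% target and 20.9% starting material, so 37.9% stands unseen. Late in a run the part not yet target is the small entry, so I reckon with that part and ask how much of it shows. Pooled over epsilon, eta and theta at 6.00 min, starting material divided by what is not yet target reads 0.360, and I carry this as the visible share, the part of what is not yet target that shows as starting material. For the last eta reading it gives 6.70% starting material against the 6.5% read, a gap inside the scatter of 0.3 percentage points.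

The forecast puts target in the flask at 91.5% (from 87% to 94%) at 12 min (from 11 min to 12 min), and reaches 64% at 4.9 min (from 4.3 min to 5.6 min), reading the steady ratio to mean that starting material “sits in fast equilibrium with an unseen intermediate”. On that target my ledger for the flask closes with 3.06% starting material and 5.44% unseen.

The flask gives 92.1% at 12.0 min and reaches 64% at 5.13 min, inside each range of the forecast.

    second catalyst + open intermediate ⇌ catalyst intermediate (K = 1500 L mol⁻¹, k = 36000 L mol⁻¹ s⁻¹)
    2 second catalyst ⇌ resting dimer, settled at all times (K = 1.70 × 10⁶ L mol⁻¹)
    starting material + free catalyst ⇌ free catalyst + open intermediate (K = 1.80, k = 1330 L mol⁻¹ s⁻¹)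
    partner + catalyst intermediate → second catalyst + target (k = 441 L mol⁻¹ s⁻¹)
    free catalyst → spent catalyst (k = 3.60 × 10⁻⁶ s⁻¹)

At 12.0 min the flask holds 2.91% starting material, where the visible share gives 2.84%, and 4.98% open intermediate, which the analysis does not show. The neighbouring flask with 0.500 equiv of partner, its other charges as in the flask, stands at 34.1% target at 12.0 min, lower than the low end of the forecast for the flask, with 32% of its partner left. The visible share gives that neighbouring flask 23.7% starting material, and it holds 23.6%, beside 42.3% open intermediate.

The earlier runs and the new flask are simulated for substances that don't exist; the scatter is artificial.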